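The numbers in the tables stem from a simulated flask for an exercise.

In this flask the complex charged stands as starting complex, complex with one exchanged or complex with two exchanged, so c(one exchanged) is the charge minus c(starting complex) minus c(two exchanged), and the last term enters as a small correction.

| flask | starting complex | incoming ligand | remark | time |
|---|---|---|---|---|
| ochre | 1 M | 3 M | the very flask that is asked about, followed so far |  |
| flask | 1.0 M | 3.00 M |  | 4.0 min |

ochre run (percent of the starting complex charged)

| time / s | complex with one exchanged / % | complex with two exchanged / % | starting complex / % |
|---|---|---|---|
| 10.0 | 20.4 | 0 | 79.0 |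
| 20.0 | 32.3 | 0.4 | 67.1 |
| 30.0 | 40.9 | 1.3 | 57.8 |
| 50.0 | 52.8 | 0.7 | 46.9 |
| 80.0 | 60.2 | 1.2 | 37.8 |

(scatter of a reading: 0.5 percentage points)

- the numbers in the tables scatter with a standard deviation of 0.5 percentage points

* equivalents of incoming ligand to starting complex, everything else as given, that leave most complex with one exchanged at 4.0 min
* the amount of complex with one exchanged then, in percent of the starting complex charged
* the amount of complex with one exchanged with the amounts as given

1. The ochre run looks contradictory. At 80.0 s, counting one incoming ligand spent per complex converted leaves 79.3% of its charge unspent, yet the loss of starting complex over equal spans of 30.0 s falls from 20 points to 9.1 points, less than before.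
2. Those spans shrink by a ratio of 0.450. Continued as a geometric series, they stop the ochre curve at a reading of 30.3% starting complex.
3. At that stop, counted the same way, 76.8% of the ligand remains unspent. The stop reads as 0.694: the stall quotient, converted complex squared over starting complex left times ligand unspent, an apparent equilibrium constant.
4. The correction scales the reading of 1.2% two exchanged in proportion to time, giving 3.6 points at 4.0 min. This reckoning therefore gives 66.1% complex with one exchanged.

The forecast differs, with 78% as given and 81% at 4.5 equiv, under the words “The optimum is shallow”.

The flask gives 66.0% as given and 69.3% at 5.13 equiv.

    starting complex + incoming ligand ⇌ leaving ligand + complex with one exchanged (K = 1.50, k = 0.00970 M⁻¹ s⁻¹)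
    complex with one exchanged + incoming ligand ⇌ leaving ligand + complex with two exchanged (K = 2.00, k = 3.10 × 10⁻⁴ M⁻¹ s⁻¹)
    incoming ligand ⇌ dormant form (K = 0.860, k = 0.0360 s⁻¹)

The flask holds 29% starting complex at 4.00 min, a quotient of 0.778. A neighbouring flask charges 1.7 M of starting complex against the same 3.00 M of incoming ligand. Solved for that charge, the quotient read from the ochre run, 0.694, leaves 41.6% starting complex. Taking off the same correction leaves 54.8% complex with one exchanged. That neighbouring flask itself holds 40% starting complex and 56.1% complex with one exchanged at 4.00 min.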